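Nothing of the substrate leaves this flask: solid substrate, dissolved substrate and target add up to the charge at every moment, so the yield is what coupling has carried across that balance.

    solid substrate ⇌ dissolved substrate, rate k1*(cs1 - [dissolved substrate]) while solid is left; crystals form when [dissolved substrate] > cs1 (cs1 = 0.37 M, k1 = 0.44 s⁻¹)
    dissolved substrate + coupling partner → target (k2 = 0.016 L mol⁻¹ s⁻¹)
    coupling partner → side product (k3 = 0.0019 s⁻¹)
    solid reagent ⇌ coupling partner, rate k4*(cs4 - [coupling partner]) while solid is left; crystals form when [coupling partner] > cs4 (cs4 = 0.63 M, k4 = 0.14 s⁻¹)

solid substrate 0.80 M; solid reagent 0.840 M; time 4.0 min

* target at 4.0 min, in percent of the solid substrate charged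
* concentration of dissolved substrate in solution at 4.0 min, in percent of saturation

I turned the constants into times. The slower dissolving, that of the solid reagent, takes 7.14 s. A dissolved substrate in solution saturated with coupling partner lasts 99.2 s, the pseudo-first-order lifetime I called the coupling time. Because the coupling time exceeds the dissolving time 13.9-fold, I took coupling as the rate-limiting step, with the solids holding the solution saturated while they last. At that pace the solid substrate lasted 1.92 min, and the dissolved rest then decayed with the coupling time, which gave 86.8 % at 4.0 min. But in this flask the solid reagent beyond saturation lasts 0.710 min once the solution is full, less than the solid substrate's time. So I committed to a yield below that figure, and no further.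

The forecast gave 64 % and 77 %, holding that “the solid reagent runs out after about a minute”.

The flask gave 64.1 % and 77.7 %. A charge of solid reagent of 0.759 M or 0.935 M moves the yield by 5 points, which could part it from the forecast.

With 1.4 M of solid reagent, the same reckoning lets the solid reagent beyond saturation last 2.60 min, longer than the solid substrate's 1.92 min but shorter than the 4.0 min of the run. My figure of 86.8 % needed coupling partner at saturation up to 4.0 min, so I expected that flask to stay below it. That flask gave 82.8 % at 4.00 min, with coupling partner down to 0.478 M, below its solubility.

(Its constants are those of an exercise, and the outcome is calculated.)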